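**Retrosynthetic overview**
- Target ⇐ desilylation and acetal hydrolysis ⇐ O‑prenylation of a benzophenone whose aldehyde is masked as a diethyl acetal and whose ketone‑flanking ring‑A oxygen is a TBS ether.
- That benzophenone ⇐ one pot from an aryl ynone and 4‑methyl‑2‑silyloxyfuran: Diels–Alder/oxa‑bridge opening builds the hydroquinone ring, then the aryl 1,1‑dimethylpropargyl ether closes the 2H‑pyran (Claisen/[1,5]‑H/oxa‑6π).
- Ynone ⇐ lithium acetylide of 3,3‑diethoxypropyne + mono‑propargylated 2,6‑dihydroxybenzaldehyde, then MnO2.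
- Ring order: the resorcinol ring is bought; the hydroquinone ring forms first and the pyran second, both in the same operation.

Assumption: the target has no stereocentre, so it is a single achiral compound and no asymmetric step is needed; it is made in the open keto‑aldehyde form drawn.

**Step 1**
Reactants: 1 4‑methylfuran‑2(5H)‑one
Product: 2 tert‑butyldimethyl[(4‑methylfuran‑2‑yl)oxy]silane
Conditions: TBSOTf, Et3N, CH2Cl2, 0 °C
Reagents that add atoms: tert‑butyldimethylsilyl triflate, CC(C)(C)[Si](C)(C)OS(=O)(=O)C(F)(F)F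
Why: Soft enolisation and O‑silylation of the butenolide (silyl dienol ether formation) gives the aromatic 2‑silyloxyfuran; no stereocentre is involved.

**Step 2**
Reactants: 3 2,6‑dihydroxybenzaldehyde; 4 3‑chloro‑3‑methylbut‑1‑yne
Product: 5 2‑hydroxy‑6‑[(2‑methylbut‑3‑yn‑2‑yl)oxy]benzaldehyde
Conditions: K2CO3, KI (cat.), CuI (cat.), acetone, 55 °C
Reagents that add atoms: none
Why: Copper‑assisted O‑propargylation (Williamson‑type etherification of a phenoxide by a tertiary propargylic chloride) stops at the mono‑ether because the remaining hydroxyl is hydrogen‑bonded to the aldehyde; no stereocentre.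

**Step 3**
Reactants: 5 2‑hydroxy‑6‑[(2‑methylbut‑3‑yn‑2‑yl)oxy]benzaldehyde; 6 3,3‑diethoxyprop‑1‑yne
Product: 8 rac‑4,4‑diethoxy‑1‑{2‑hydroxy‑6‑[(2‑methylbut‑3‑yn‑2‑yl)oxy]phenyl}but‑2‑yn‑1‑ol, via lithium acetylide 7 (not isolated)
Conditions: 6 (3 equiv), n‑BuLi, THF, −78 °C; then 5, −78 → −30 °C; aq NH4Cl
Reagents that add atoms: none
Why: 1,2‑Addition of a lithium acetylide to the aldehyde (the first equivalent is spent on the phenol, hence the excess, and −78 °C keeps proton exchange with the ether's terminal alkyne slow); the new carbinol centre is racemic and is removed in step 4.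

**Step 4**
Reactants: 8 rac‑4,4‑diethoxy‑1‑{2‑hydroxy‑6‑[(2‑methylbut‑3‑yn‑2‑yl)oxy]phenyl}but‑2‑yn‑1‑ol
Product: 9 4,4‑diethoxy‑1‑{2‑hydroxy‑6‑[(2‑methylbut‑3‑yn‑2‑yl)oxy]phenyl}but‑2‑yn‑1‑one
Conditions: MnO2 (activated, excess), CH2Cl2, rt
Reagents that add atoms: none
Why: MnO2 oxidation of a benzylic–propargylic alcohol is selective and neutral, so the phenol and acetal survive and base‑triggered cyclisation of the o‑alkynoylphenol to a chromone is avoided; the stereocentre of 8 is erased.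

**Step 5**
Reactants: 9 4,4‑diethoxy‑1‑{2‑hydroxy‑6‑[(2‑methylbut‑3‑yn‑2‑yl)oxy]phenyl}but‑2‑yn‑1‑one; 2 tert‑butyldimethyl[(4‑methylfuran‑2‑yl)oxy]silane
Product: 14 {2‑[(tert‑butyldimethylsilyl)oxy]‑6‑(diethoxymethyl)‑5‑hydroxy‑4‑methylphenyl}(7‑hydroxy‑2,2‑dimethyl‑2H‑chromen‑8‑yl)methanone, via O‑TMS ynone 10 (not isolated), via oxanorbornadiene cycloadduct 11 (not isolated), via silylated propargyl ether benzophenone 12 (not isolated), via O‑TMS chromene 13 (not isolated)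
Conditions: BSA (1.2 equiv), PhMe, rt; 2 (1.5 equiv), rt → 60 °C; then 140 °C (sealed tube); then MeOH, rt
Reagents that add atoms: none
Why: Proposed new method: a one‑pot merger of two known pericyclic ring constructions, in which furan C5 (the nucleophilic diene terminus, reinforced by the 4‑methyl group) bonds to the acetal‑bearing β‑carbon of the ynone and C2 to the α‑carbon in an asynchronous Diels–Alder reaction, the 7‑oxanorbornadiene 11 opens at the silyloxy‑stabilised bridgehead and tautomerises to the hydroquinone mono‑silyl ether 12 (silyl oxygen next to the aroyl group, free OH next to the acetal), and at 140 °C the aryl 1,1‑dimethylpropargyl ether undergoes ortho‑Claisen rearrangement, enolisation, [1,5]‑H shift and oxa‑6π electrocyclisation at its only free ortho position to close the 2H‑pyran; the closest known reaction types are the 2‑silyloxyfuran/alkyne Diels–Alder route to para‑silyloxyphenols and the thermal aryl propargyl ether to 2H‑chromene rearrangement, BSA only masks the phenol transiently, and no stereocentre survives (11 is racemic and aromatises).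

**Step 6**
Reactants: 14 {2‑[(tert‑butyldimethylsilyl)oxy]‑6‑(diethoxymethyl)‑5‑hydroxy‑4‑methylphenyl}(7‑hydroxy‑2,2‑dimethyl‑2H‑chromen‑8‑yl)methanone; 15 1‑bromo‑3‑methylbut‑2‑ene (prenyl bromide)
Product: 16 {2‑[(tert‑butyldimethylsilyl)oxy]‑6‑(diethoxymethyl)‑4‑methyl‑5‑[(3‑methylbut‑2‑en‑1‑yl)oxy]phenyl}(7‑hydroxy‑2,2‑dimethyl‑2H‑chromen‑8‑yl)methanone
Conditions: K2CO3, acetone, 45 °C
Reagents that add atoms: none
Why: Williamson etherification at the only phenol that is neither silylated nor hydrogen‑bonded to a carbonyl (its ortho carbon carries the acetal, not the aldehyde), while the chromenol OH stays chelated to the ketone; no stereocentre.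

**Step 7**
Reactants: 16 {2‑[(tert‑butyldimethylsilyl)oxy]‑6‑(diethoxymethyl)‑4‑methyl‑5‑[(3‑methylbut‑2‑en‑1‑yl)oxy]phenyl}(7‑hydroxy‑2,2‑dimethyl‑2H‑chromen‑8‑yl)methanone
Product: 18 2‑(7‑hydroxy‑2,2‑dimethyl‑2H‑chromene‑8‑carbonyl)‑3‑hydroxy‑5‑methyl‑6‑[(3‑methylbut‑2‑en‑1‑yl)oxy]benzaldehyde, via phenol acetal 17 (not isolated)
Conditions: TBAF, THF, 0 °C; then 1 M aq HCl, rt
Reagents that add atoms: water, O
Why: Fluoride‑induced Si–O cleavage followed by specific‑acid acetal hydrolysis; dilute acid at rt leaves the aryl prenyl ether and the chromene intact, and there is no stereocentre to scramble.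

**Compound list**
1 | 4‑methylfuran‑2(5H)‑one | CC1=CC(=O)OC1 | starting material
2 | tert‑butyldimethyl[(4‑methylfuran‑2‑yl)oxy]silane | Cc1coc(O[Si](C)(C)C(C)(C)C)c1 | intermediate
3 | 2,6‑dihydroxybenzaldehyde | O=Cc1c(O)cccc1O | starting material
4 | 3‑chloro‑3‑methylbut‑1‑yne | CC(C)(Cl)C#C | starting material
5 | 2‑hydroxy‑6‑[(2‑methylbut‑3‑yn‑2‑yl)oxy]benzaldehyde | O=Cc1c(O)cccc1OC(C)(C)C#C | intermediate
6 | 3,3‑diethoxyprop‑1‑yne | CCOC(OCC)C#C | starting material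
7 | (3,3‑diethoxyprop‑1‑yn‑1‑yl)lithium | [Li]C#CC(OCC)OCC | intermediate
8 | rac‑4,4‑diethoxy‑1‑{2‑hydroxy‑6‑[(2‑methylbut‑3‑yn‑2‑yl)oxy]phenyl}but‑2‑yn‑1‑ol (racemic carbinol) | CCOC(OCC)C#CC(O)c1c(O)cccc1OC(C)(C)C#C | intermediate
9 | 4,4‑diethoxy‑1‑{2‑hydroxy‑6‑[(2‑methylbut‑3‑yn‑2‑yl)oxy]phenyl}but‑2‑yn‑1‑one | CCOC(OCC)C#CC(=O)c1c(O)cccc1OC(C)(C)C#C | intermediate
10 | 4,4‑diethoxy‑1‑{2‑[(2‑methylbut‑3‑yn‑2‑yl)oxy]‑6‑[(trimethylsilyl)oxy]phenyl}but‑2‑yn‑1‑one | CCOC(OCC)C#CC(=O)c1c(O[Si](C)(C)C)cccc1OC(C)(C)C#C | intermediate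
11 | rac‑{1‑[(tert‑butyldimethylsilyl)oxy]‑3‑(diethoxymethyl)‑5‑methyl‑7‑oxabicyclo[2.2.1]hepta‑2,5‑dien‑2‑yl}{2‑[(2‑methylbut‑3‑yn‑2‑yl)oxy]‑6‑[(trimethylsilyl)oxy]phenyl}methanone (racemic) | CCOC(OCC)C1=C(C(=O)c3c(O[Si](C)(C)C)cccc3OC(C)(C)C#C)C2(O[Si](C)(C)C(C)(C)C)C=C(C)C1O2 | intermediate
12 | {2‑[(tert‑butyldimethylsilyl)oxy]‑6‑(diethoxymethyl)‑5‑hydroxy‑4‑methylphenyl}{2‑[(2‑methylbut‑3‑yn‑2‑yl)oxy]‑6‑[(trimethylsilyl)oxy]phenyl}methanone | CCOC(OCC)c1c(O)c(C)cc(O[Si](C)(C)C(C)(C)C)c1C(=O)c2c(O[Si](C)(C)C)cccc2OC(C)(C)C#C | intermediate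
13 | {2‑[(tert‑butyldimethylsilyl)oxy]‑6‑(diethoxymethyl)‑5‑hydroxy‑4‑methylphenyl}{2,2‑dimethyl‑7‑[(trimethylsilyl)oxy]‑2H‑chromen‑8‑yl}methanone | CCOC(OCC)c1c(O)c(C)cc(O[Si](C)(C)C(C)(C)C)c1C(=O)c2c(O[Si](C)(C)C)ccc3c2OC(C)(C)C=C3 | intermediate
14 | {2‑[(tert‑butyldimethylsilyl)oxy]‑6‑(diethoxymethyl)‑5‑hydroxy‑4‑methylphenyl}(7‑hydroxy‑2,2‑dimethyl‑2H‑chromen‑8‑yl)methanone | CCOC(OCC)c1c(O)c(C)cc(O[Si](C)(C)C(C)(C)C)c1C(=O)c2c(O)ccc3c2OC(C)(C)C=C3 | intermediate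
15 | 1‑bromo‑3‑methylbut‑2‑ene | CC(C)=CCBr | starting material
16 | {2‑[(tert‑butyldimethylsilyl)oxy]‑6‑(diethoxymethyl)‑4‑methyl‑5‑[(3‑methylbut‑2‑en‑1‑yl)oxy]phenyl}(7‑hydroxy‑2,2‑dimethyl‑2H‑chromen‑8‑yl)methanone | CCOC(OCC)c1c(OCC=C(C)C)c(C)cc(O[Si](C)(C)C(C)(C)C)c1C(=O)c2c(O)ccc3c2OC(C)(C)C=C3 | intermediate
17 | {6‑(diethoxymethyl)‑2‑hydroxy‑4‑methyl‑5‑[(3‑methylbut‑2‑en‑1‑yl)oxy]phenyl}(7‑hydroxy‑2,2‑dimethyl‑2H‑chromen‑8‑yl)methanone | CCOC(OCC)c1c(OCC=C(C)C)c(C)cc(O)c1C(=O)c2c(O)ccc3c2OC(C)(C)C=C3 | intermediate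
18 | 2‑(7‑hydroxy‑2,2‑dimethyl‑2H‑chromene‑8‑carbonyl)‑3‑hydroxy‑5‑methyl‑6‑[(3‑methylbut‑2‑en‑1‑yl)oxy]benzaldehyde | CC(C)=CCOc1c(C)cc(O)c(C(=O)c2c(O)ccc3c2OC(C)(C)C=C3)c1C=O | target

**Step count**
Total steps: 7. Longest linear sequence: 6 (3 → 5 → 8 → 9 → 14 → 16 → 18); step 1 is the side branch.

**Three steps most likely to fail**

Step 5 (cascade). The silyloxyfuran may give a vinylogous Michael adduct instead of the cycloadduct, or the thermal stage may damage the acetal or hydroquinone. The fallback sets out from 9 and returns at 17; it separates the two ring closures and protects the phenol covalently. TBSOTf/2,6‑lutidine converts 9 into the ynone silyl ether F1. Cycloaddition with 2 (PhMe, 60 °C) is stopped at the isolated bis‑silyl propargyl ether benzophenone F2. The pyran is then closed by gold(I)‑catalysed 6‑endo hydroarylation of the propargyl ether (Ph3PAuNTf2 cat., CH2Cl2, rt), not thermally, to give the bis‑silyl chromene F3. Prenylation with 15 (K2CO3, acetone) gives the prenyl ether F4, and TBAF (2.2 equiv) removes both silyl groups to give 17, which is hydrolysed as in step 7.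

Step 3 (acetylide addition to an unprotected salicylaldehyde that carries a terminal alkyne). The fallback sets out from 4 and from 6 (as 7) and returns at 9; it replaces addition/oxidation by an acyl substitution on a non‑phenolic electrophile. Purchased 5‑hydroxy‑2,2‑dimethyl‑4H‑1,3‑benzodioxin‑4‑one F5 is etherified with 4 (K2CO3, KI, CuI, acetone) to the propargyl ether dioxinone F6. Lithium acetylide 7 (1.05 equiv, THF, −78 °C) attacks the lactone carbonyl and the tetrahedral intermediate expels acetone. The ortho‑phenoxide so formed shields the new ynone from a second addition, and a cold AcOH quench gives 9 directly, without carbinol 8 and without the oxidation.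

Step 7 (acid hydrolysis next to an aryl prenyl ether). The fallback sets out from 14 and returns at 18; it changes the order so that no prenyl ether ever meets acid. The acetal of 14 is hydrolysed first (PPTS, acetone–H2O, 40 °C) to the hydroxy‑aldehyde F7. O‑Prenylation with 15 (K2CO3, DMF, rt) gives the prenylated aldehyde silyl ether F8. Buffered TBAF/AcOH (THF, 0 °C) then frees the last phenol and gives 18.

**Further compounds**
F1 | step 5 | 1‑{2‑[(tert‑butyldimethylsilyl)oxy]‑6‑[(2‑methylbut‑3‑yn‑2‑yl)oxy]phenyl}‑4,4‑diethoxybut‑2‑yn‑1‑one | CCOC(OCC)C#CC(=O)c1c(O[Si](C)(C)C(C)(C)C)cccc1OC(C)(C)C#C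
F2 | step 5 | {2‑[(tert‑butyldimethylsilyl)oxy]‑6‑(diethoxymethyl)‑5‑hydroxy‑4‑methylphenyl}{2‑[(tert‑butyldimethylsilyl)oxy]‑6‑[(2‑methylbut‑3‑yn‑2‑yl)oxy]phenyl}methanone | CCOC(OCC)c1c(O)c(C)cc(O[Si](C)(C)C(C)(C)C)c1C(=O)c2c(O[Si](C)(C)C(C)(C)C)cccc2OC(C)(C)C#C
F3 | step 5 | {2‑[(tert‑butyldimethylsilyl)oxy]‑6‑(diethoxymethyl)‑5‑hydroxy‑4‑methylphenyl}{7‑[(tert‑butyldimethylsilyl)oxy]‑2,2‑dimethyl‑2H‑chromen‑8‑yl}methanone | CCOC(OCC)c1c(O)c(C)cc(O[Si](C)(C)C(C)(C)C)c1C(=O)c2c(O[Si](C)(C)C(C)(C)C)ccc3c2OC(C)(C)C=C3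
F4 | step 5 | {2‑[(tert‑butyldimethylsilyl)oxy]‑6‑(diethoxymethyl)‑4‑methyl‑5‑[(3‑methylbut‑2‑en‑1‑yl)oxy]phenyl}{7‑[(tert‑butyldimethylsilyl)oxy]‑2,2‑dimethyl‑2H‑chromen‑8‑yl}methanone | CCOC(OCC)c1c(OCC=C(C)C)c(C)cc(O[Si](C)(C)C(C)(C)C)c1C(=O)c2c(O[Si](C)(C)C(C)(C)C)ccc3c2OC(C)(C)C=C3
F5 | step 3 | 5‑hydroxy‑2,2‑dimethyl‑4H‑1,3‑benzodioxin‑4‑one | CC1(C)OC(=O)c2c(O)cccc2O1
F6 | step 3 | 2,2‑dimethyl‑5‑[(2‑methylbut‑3‑yn‑2‑yl)oxy]‑4H‑1,3‑benzodioxin‑4‑one | CC1(C)OC(=O)c2c(OC(C)(C)C#C)cccc2O1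
F7 | step 7 | 3‑[(tert‑butyldimethylsilyl)oxy]‑6‑hydroxy‑2‑(7‑hydroxy‑2,2‑dimethyl‑2H‑chromene‑8‑carbonyl)‑5‑methylbenzaldehyde | O=Cc1c(O)c(C)cc(O[Si](C)(C)C(C)(C)C)c1C(=O)c2c(O)ccc3c2OC(C)(C)C=C3
F8 | step 7 | 3‑[(tert‑butyldimethylsilyl)oxy]‑2‑(7‑hydroxy‑2,2‑dimethyl‑2H‑chromene‑8‑carbonyl)‑5‑methyl‑6‑[(3‑methylbut‑2‑en‑1‑yl)oxy]benzaldehyde | CC(C)=CCOc1c(C)cc(O[Si](C)(C)C(C)(C)C)c(C(=O)c2c(O)ccc3c2OC(C)(C)C=C3)c1C=O
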